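**Strategy.** Ring A is built last, on a finished 2-aryl-3-benzyloxy-4-pyranone (rings C and B). The feature exploited is its substitution pattern on the C4a=C8a bond: para oxygens at C5 and C8 with C6–H and C7–OMe between them, the signature of a hydroquinone monoether from a chromium carbene benzannulation. In one operation the carbene carbon (C5), methoxyacetylene (C6, C7) and a CO ligand (C8) form C5–C6, C7–C8 and C8–C8a and close ring A with the two para oxygens differentiated. The precursor is a pentacarbonylchromium methoxycarbene on the free alpha carbon of the pyranone, made from the pyranonecarboxylic acid chloride and K2Cr(CO)5.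

Key step: step 9

Remark 1: the target has no stereocentre. Enaminone 6 and its acylation product 8 are mobile at the aminomethylene double bond, and 8 is racemic at a carbon that becomes sp2 in 9, so their SMILES carry no stereo descriptors.
Remark 2: chromium–carbon bonds are drawn as formal double bonds, and complex 19 is written as arene plus Cr(CO)3 fragment without the hapto bonds.
Remark 3: methoxyacetylene (18) is volatile and is handled only as a cold, titrated THF solution.

**Route**

Step 1
Reactants: 1 methyl 3,5-dihydroxy-4-methoxybenzoate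
Product: 2 methyl 3,5-bis(benzyloxy)-4-methoxybenzoate
Conditions: BnBr (2.3 equiv), K2CO3, DMF, 60 °C
Reagents that add atoms: benzyl bromide, BrCc1ccccc1
Why: Williamson ether synthesis on the two equivalent phenols; the ester and the 4-OMe group are inert to carbonate.

Step 2
Reactants: 2 methyl 3,5-bis(benzyloxy)-4-methoxybenzoate
Product: 3 3,5-bis(benzyloxy)-4-methoxybenzoic acid
Conditions: LiOH, THF/MeOH/H2O, 50 °C; then 1 M HCl
Reagents that add atoms: lithium hydroxide, [Li+].[OH-]
Why: Saponification of an unhindered methyl benzoate by acyl–oxygen cleavage; benzyl and methyl aryl ethers are stable to hydroxide.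

Step 3
Reactants: 4 tert-butyl 4-chloro-3-oxobutanoate
Product: 5 tert-butyl 4-(benzyloxy)-3-oxobutanoate
Conditions: BnOH, NaH (2.2 equiv), THF, 0 °C to rt; then 1 M HCl, 0 °C
Reagents that add atoms: benzyl alcohol, OCc1ccccc1
Why: Williamson-type displacement of the terminal chloride by sodium benzyloxide on the sodium enolate of the keto ester, which shields ketone and ester from the alkoxide, while the tert-butyl ester resists transesterification.

Step 4
Reactants: 5 tert-butyl 4-(benzyloxy)-3-oxobutanoate
Product: 6 tert-butyl 4-(benzyloxy)-2-[(dimethylamino)methylidene]-3-oxobutanoate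
Conditions: Me2NCH(OMe)2 (1.2 equiv), toluene, rt
Reagents that add atoms: N,N-dimethylformamide dimethyl acetal, COC(OC)N(C)C
Why: Enaminone formation by condensation of the amide acetal at the doubly activated C2 methylene, the less acidic benzyloxymethylene at C4 staying free for the next step.

Step 5
Reactants: 3 3,5-bis(benzyloxy)-4-methoxybenzoic acid; 6 tert-butyl 4-(benzyloxy)-2-[(dimethylamino)methylidene]-3-oxobutanoate
Product: 9 tert-butyl 5-(benzyloxy)-6-[3,5-bis(benzyloxy)-4-methoxyphenyl]-4-oxo-4H-pyran-3-carboxylate, via aroyl chloride 7 (not isolated), via acylated enaminone 8 (not isolated)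
Conditions: 3, (COCl)2, cat. DMF, CH2Cl2, rt, evaporate; 6, LiN(SiMe3)2 (2.4 equiv), THF, −78 °C, then 7; then 1 M HCl, rt
Reagents that add atoms: none
Why: Claisen-type C-acylation of the enaminone dienolate (deprotonated at its only acidic site, C4) by the aroyl chloride, then acid-induced 6-endo addition of the new enol oxygen to the aminomethylene carbon with loss of dimethylamine, the established enaminone-anion route to 4-oxopyran-3-carboxylates.

Step 6
Reactants: 9 tert-butyl 5-(benzyloxy)-6-[3,5-bis(benzyloxy)-4-methoxyphenyl]-4-oxo-4H-pyran-3-carboxylate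
Product: 10 5-(benzyloxy)-6-[3,5-bis(benzyloxy)-4-methoxyphenyl]-4-oxo-4H-pyran-3-carboxylic acid
Conditions: CF3CO2H/CH2Cl2 (1:4), 0 °C to rt
Reagents that add atoms: none
Why: Acidolysis of the tert-butyl ester through the tert-butyl cation avoids hydroxide, which would open the pyranone at its unsubstituted C2, and benzyl aryl ethers should tolerate brief exposure to dilute acid.

Step 7
Reactants: 10 5-(benzyloxy)-6-[3,5-bis(benzyloxy)-4-methoxyphenyl]-4-oxo-4H-pyran-3-carboxylic acid; 11 chromium hexacarbonyl
Product: 15 pentacarbonyl{[5-(benzyloxy)-6-(3,5-bis(benzyloxy)-4-methoxyphenyl)-4-oxo-4H-pyran-3-yl](methoxy)methylidene}chromium, via pyranone acid chloride 12 (not isolated), via dipotassium pentacarbonylchromate 13 (not isolated), via potassium acylchromate 14 (not isolated)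
Conditions: 10, (COCl)2, cat. DMF, CH2Cl2, 0 °C, evaporate; Cr(CO)6, KC8 (2.1 equiv), THF, −78 to 0 °C; add 12, −78 to 0 °C; then Me3OBF4, CH2Cl2, 0 °C
Reagents that add atoms: trimethyloxonium tetrafluoroborate, C[O+](C)C.F[B-](F)(F)F
Why: Semmelhack–Hegedus synthesis of a Fischer carbene complex, in which the pentacarbonylchromate dianion is acylated by the acid chloride and the anionic acyl oxygen is then methylated by the Meerwein salt, so that no organolithium meets the pyranone carbonyl and no halogenation near the electron-rich aryl ring is needed.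

Step 8
Reactants: 16 chloroacetaldehyde dimethyl acetal
Product: 18 methoxyacetylene, via sodium methoxyacetylide 17 (not isolated)
Conditions: NaNH2 (3 equiv), liq. NH3, −33 °C; evaporate NH3; cold sat. aq NaCl, distil into −78 °C trap, store as THF solution
Reagents that add atoms: none
Why: Two successive amide-induced eliminations (methanol, then HCl) give the ynol ether, which is held as its sodium acetylide and released by water, the standard preparation of alkoxyacetylenes from chloroacetals.

Step 9
Reactants: 15 pentacarbonyl{[5-(benzyloxy)-6-(3,5-bis(benzyloxy)-4-methoxyphenyl)-4-oxo-4H-pyran-3-yl](methoxy)methylidene}chromium; 18 methoxyacetylene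
Product: 20 3-(benzyloxy)-2-[3,5-bis(benzyloxy)-4-methoxyphenyl]-8-hydroxy-5,7-dimethoxy-4H-chromen-4-one, via arene tricarbonylchromium complex 19 (not isolated)
Conditions: 18 (3 equiv, slow addition), THF, 50 °C, argon, sealed vessel; then air, MeCN, rt
Reagents that add atoms: none
Why: Proposed new method: thermal loss of one CO from 15 should let 18 insert into the Cr=C bond with its nucleophilic CH terminus bonding to the electrophilic carbene carbon (C5–C6), the methoxy-bearing carbon becoming the new carbene centre, where CO insertion (C7–C8) gives a dienylketene that closes ring A by a six-electron electrocyclisation onto the pyranone CH carbon (C8–C8a); tautomerisation of the cyclohexadienone then gives the phenol, first as its Cr(CO)3 complex 19, which air decomplexes. The closest known reaction type is the Dötz benzannulation of alkenyl- and heteroaryl(alkoxy)carbene chromium complexes with alkynes, and the known cyclisation of dienyl(alkoxy)carbene complexes to ortho-alkoxyphenols indicates that an alkoxy-stabilised insertion intermediate of this kind can still take up CO and close. Ring A is closed in the electrocyclic mode, the C4a=C8a double bond of the pyranone serving as the two-electron component that an aryl or alkenyl group normally provides. No stereocentre is formed, so nothing needs to be controlled there. The step needs regioselective alkyne insertion (OMe at C7, H at C6), which the steric rule for terminal alkynes and the polarisation of the ynol ether both favour, and it needs CO insertion to outpace cyclopentannulation or a second alkyne insertion, for which chromium, the donor solvent THF and slow addition of 18 are chosen.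

Step 10
Reactants: 20 3-(benzyloxy)-2-[3,5-bis(benzyloxy)-4-methoxyphenyl]-8-hydroxy-5,7-dimethoxy-4H-chromen-4-one
Product: 21 3-(benzyloxy)-2-[3,5-bis(benzyloxy)-4-methoxyphenyl]-7-methoxy-4H-chromene-4,5,8-trione
Conditions: PhI(OAc)2 (1.1 equiv), MeCN/H2O (2:1), 0 °C
Reagents that add atoms: water, O
Why: Oxidative demethylation of a para-methoxyphenol, in which the phenol binds to iodine, water attacks the para carbon C5 and the hemiketal loses methanol to give the 5,8-quinone; ring B has no free phenol and no para-dialkoxy pair and should stay untouched.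

Step 11
Reactants: 21 3-(benzyloxy)-2-[3,5-bis(benzyloxy)-4-methoxyphenyl]-7-methoxy-4H-chromene-4,5,8-trione
Product: 22 2-(3,5-dihydroxy-4-methoxyphenyl)-3,5,8-trihydroxy-7-methoxy-4H-chromen-4-one
Conditions: H2 (1 atm), Pd/C (10%), EtOAc/MeOH, rt; filter under argon
Reagents that add atoms: none
Why: Catalytic hydrogenation reduces the quinone to the 5,8-hydroquinone and hydrogenolysis removes the three benzyl ethers in the same operation, while the C2=C3 bond of the flavonol, part of a vinylogous ester, is expected to survive these mild conditions.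

**Compound list**

1 | methyl 3,5-dihydroxy-4-methoxybenzoate | COC(=O)c1cc(O)c(OC)c(O)c1 | starting material
2 | methyl 3,5-bis(benzyloxy)-4-methoxybenzoate | COC(=O)c1cc(OCc2ccccc2)c(OC)c(OCc2ccccc2)c1 | intermediate
3 | 3,5-bis(benzyloxy)-4-methoxybenzoic acid | OC(=O)c1cc(OCc2ccccc2)c(OC)c(OCc2ccccc2)c1 | intermediate
4 | tert-butyl 4-chloro-3-oxobutanoate | CC(C)(C)OC(=O)CC(=O)CCl | starting material
5 | tert-butyl 4-(benzyloxy)-3-oxobutanoate | CC(C)(C)OC(=O)CC(=O)COCc1ccccc1 | intermediate
6 | tert-butyl 4-(benzyloxy)-2-[(dimethylamino)methylidene]-3-oxobutanoate | CN(C)C=C(C(=O)OC(C)(C)C)C(=O)COCc1ccccc1 | intermediate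
7 | 3,5-bis(benzyloxy)-4-methoxybenzoyl chloride | ClC(=O)c1cc(OCc2ccccc2)c(OC)c(OCc2ccccc2)c1 | intermediate (not isolated)
8 | tert-butyl 4-(benzyloxy)-5-[3,5-bis(benzyloxy)-4-methoxyphenyl]-2-[(dimethylamino)methylidene]-3,5-dioxopentanoate | CN(C)C=C(C(=O)OC(C)(C)C)C(=O)C(OCc1ccccc1)C(=O)c1cc(OCc2ccccc2)c(OC)c(OCc2ccccc2)c1 | intermediate (not isolated)
9 | tert-butyl 5-(benzyloxy)-6-[3,5-bis(benzyloxy)-4-methoxyphenyl]-4-oxo-4H-pyran-3-carboxylate | CC(C)(C)OC(=O)c1coc(-c2cc(OCc3ccccc3)c(OC)c(OCc3ccccc3)c2)c(OCc2ccccc2)c1=O | intermediate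
10 | 5-(benzyloxy)-6-[3,5-bis(benzyloxy)-4-methoxyphenyl]-4-oxo-4H-pyran-3-carboxylic acid | OC(=O)c1coc(-c2cc(OCc3ccccc3)c(OC)c(OCc3ccccc3)c2)c(OCc2ccccc2)c1=O | intermediate
11 | chromium hexacarbonyl, Cr(CO)6 | O=C=[Cr](=C=O)(=C=O)(=C=O)(=C=O)=C=O | starting material
12 | 5-(benzyloxy)-6-[3,5-bis(benzyloxy)-4-methoxyphenyl]-4-oxo-4H-pyran-3-carbonyl chloride | ClC(=O)c1coc(-c2cc(OCc3ccccc3)c(OC)c(OCc3ccccc3)c2)c(OCc2ccccc2)c1=O | intermediate (not isolated)
13 | dipotassium pentacarbonylchromate, K2Cr(CO)5 | [K+].[K+].O=C=[Cr-2](=C=O)(=C=O)(=C=O)=C=O | intermediate (not isolated)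
14 | potassium pentacarbonyl[5-(benzyloxy)-6-(3,5-bis(benzyloxy)-4-methoxyphenyl)-4-oxo-4H-pyran-3-carbonyl]chromate | [K+].[O-]C(=[Cr](=C=O)(=C=O)(=C=O)(=C=O)=C=O)c1coc(-c2cc(OCc3ccccc3)c(OC)c(OCc3ccccc3)c2)c(OCc2ccccc2)c1=O | intermediate (not isolated)
15 | pentacarbonyl{[5-(benzyloxy)-6-(3,5-bis(benzyloxy)-4-methoxyphenyl)-4-oxo-4H-pyran-3-yl](methoxy)methylidene}chromium | COC(=[Cr](=C=O)(=C=O)(=C=O)(=C=O)=C=O)c1coc(-c2cc(OCc3ccccc3)c(OC)c(OCc3ccccc3)c2)c(OCc2ccccc2)c1=O | intermediate
16 | chloroacetaldehyde dimethyl acetal | COC(CCl)OC | starting material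
17 | sodium methoxyacetylide | [Na+].[C-]#COC | intermediate (not isolated)
18 | methoxyacetylene | COC#C | intermediate
19 | tricarbonylchromium complex of 20, hexahapto-bound through ring A | COc1cc(OC)c2c(=O)c(OCc3ccccc3)c(-c3cc(OCc4ccccc4)c(OC)c(OCc4ccccc4)c3)oc2c1O.O=C=[Cr](=C=O)=C=O | intermediate (not isolated)
20 | 3-(benzyloxy)-2-[3,5-bis(benzyloxy)-4-methoxyphenyl]-8-hydroxy-5,7-dimethoxy-4H-chromen-4-one | COc1cc(OC)c2c(=O)c(OCc3ccccc3)c(-c3cc(OCc4ccccc4)c(OC)c(OCc4ccccc4)c3)oc2c1O | intermediate
21 | 3-(benzyloxy)-2-[3,5-bis(benzyloxy)-4-methoxyphenyl]-7-methoxy-4H-chromene-4,5,8-trione | COC1=CC(=O)c2c(=O)c(OCc3ccccc3)c(-c3cc(OCc4ccccc4)c(OC)c(OCc4ccccc4)c3)oc2C1=O | intermediate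
22 | 2-(3,5-dihydroxy-4-methoxyphenyl)-3,5,8-trihydroxy-7-methoxy-4H-chromen-4-one | COc1cc(O)c2c(=O)c(O)c(-c3cc(O)c(OC)c(O)c3)oc2c1O | target

**Step count**

Total: 11 steps. Longest linear sequence: 8 steps (1, 2, 5, 6, 7, 9, 10, 11; the branch through steps 3 and 4 is equally long).

**Steps most likely to fail**

1. Step 9. The reaction may stall after alkyne insertion, because the new carbene centre is alkoxy-stabilised and may not take up CO. It may also divert to cyclopentannulation or to a second alkyne insertion, so that ring A does not close as the phenol. The fallback uses classical flavone chemistry, sets out from 3 (through its chloride 7, made as in step 5) and returns at 21.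
   - Acylation of commercial 1-(2-hydroxy-3,4,6-trimethoxyphenyl)ethanone with 7 in pyridine should give 2-acetyl-3,5,6-trimethoxyphenyl 3,5-bis(benzyloxy)-4-methoxybenzoate F1.
   - Baker–Venkataraman rearrangement (KOH, pyridine, 50 °C) should give 1-[3,5-bis(benzyloxy)-4-methoxyphenyl]-3-(2-hydroxy-3,4,6-trimethoxyphenyl)propane-1,3-dione F2.
   - Cyclodehydration (p-TsOH, toluene, 80 °C) should give 2-[3,5-bis(benzyloxy)-4-methoxyphenyl]-5,7,8-trimethoxy-4H-chromen-4-one F3.
   - Epoxidation of C2=C3 with dimethyldioxirane and acid-induced opening should give 2-[3,5-bis(benzyloxy)-4-methoxyphenyl]-3-hydroxy-5,7,8-trimethoxy-4H-chromen-4-one F4.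
   - Benzylation (BnBr, K2CO3, DMF) should give 3-(benzyloxy)-2-[3,5-bis(benzyloxy)-4-methoxyphenyl]-5,7,8-trimethoxy-4H-chromen-4-one F5.
   - Oxidative demethylation of the para-dimethoxy pair with Ce(NH4)2(NO3)6 in MeCN/H2O should then give quinone 21.

2. Step 7. Electron transfer from the strongly reducing chromate dianion to the pyranone, or its conjugate addition at the unsubstituted ring carbon, may compete with acylation at the acid chloride. The fallback is the organometallic carbene synthesis, sets out from 10 and returns at 15.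
   - Thermal decarboxylation (Cu powder, quinoline, 180 °C) should give 3-(benzyloxy)-2-[3,5-bis(benzyloxy)-4-methoxyphenyl]-4H-pyran-4-one F6.
   - Alpha-iodination with I2/pyridine should give 3-(benzyloxy)-2-[3,5-bis(benzyloxy)-4-methoxyphenyl]-5-iodo-4H-pyran-4-one F7. It proceeds by conjugate addition of pyridine, iodination of the enolate and elimination, and so spares the electron-rich aryl ring.
   - Iodine–magnesium exchange with iPrMgCl·LiCl in THF at −40 °C should give [5-(benzyloxy)-6-(3,5-bis(benzyloxy)-4-methoxyphenyl)-4-oxo-4H-pyran-3-yl]magnesium chloride F8.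
   - Addition of F8 to Cr(CO)6 (11) should give the chloromagnesium salt of the acylchromate anion of 14, chloromagnesium pentacarbonyl(pyranonecarbonyl)chromate F9.
   - Me3OBF4 in CH2Cl2 then methylates F9 to 15.

3. Step 5. Acylation of the dienolate on oxygen, or a second acylation of the product enolate, may consume the aroyl chloride without forming the carbon–carbon bond. The fallback reverses the order of bond formation, sets out from 5 and 2 and returns at 9.
   - The dianion of 5 (NaH, then n-BuLi, THF, 0 °C) is acylated at its terminal carbon by methyl ester 2 in a Claisen condensation, which should give tert-butyl 4-(benzyloxy)-5-[3,5-bis(benzyloxy)-4-methoxyphenyl]-3,5-dioxopentanoate F10.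
   - Condensation with Me2NCH(OMe)2 at the C2 methylene then gives 8, which closes to 9 on treatment with dilute acid as in step 5.

**Further compounds**

F1 | step 9 | 2-acetyl-3,5,6-trimethoxyphenyl 3,5-bis(benzyloxy)-4-methoxybenzoate | CC(=O)c1c(OC)cc(OC)c(OC)c1OC(=O)c1cc(OCc2ccccc2)c(OC)c(OCc2ccccc2)c1
F2 | step 9 | 1-[3,5-bis(benzyloxy)-4-methoxyphenyl]-3-(2-hydroxy-3,4,6-trimethoxyphenyl)propane-1,3-dione | COc1cc(OC)c(C(=O)CC(=O)c2cc(OCc3ccccc3)c(OC)c(OCc3ccccc3)c2)c(O)c1OC
F3 | step 9 | 2-[3,5-bis(benzyloxy)-4-methoxyphenyl]-5,7,8-trimethoxy-4H-chromen-4-one | COc1cc(OC)c2c(=O)cc(-c3cc(OCc4ccccc4)c(OC)c(OCc4ccccc4)c3)oc2c1OC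
F4 | step 9 | 2-[3,5-bis(benzyloxy)-4-methoxyphenyl]-3-hydroxy-5,7,8-trimethoxy-4H-chromen-4-one | COc1cc(OC)c2c(=O)c(O)c(-c3cc(OCc4ccccc4)c(OC)c(OCc4ccccc4)c3)oc2c1OC
F5 | step 9 | 3-(benzyloxy)-2-[3,5-bis(benzyloxy)-4-methoxyphenyl]-5,7,8-trimethoxy-4H-chromen-4-one | COc1cc(OC)c2c(=O)c(OCc3ccccc3)c(-c3cc(OCc4ccccc4)c(OC)c(OCc4ccccc4)c3)oc2c1OC
F6 | step 7 | 3-(benzyloxy)-2-[3,5-bis(benzyloxy)-4-methoxyphenyl]-4H-pyran-4-one | O=c1ccoc(-c2cc(OCc3ccccc3)c(OC)c(OCc3ccccc3)c2)c1OCc1ccccc1
F7 | step 7 | 3-(benzyloxy)-2-[3,5-bis(benzyloxy)-4-methoxyphenyl]-5-iodo-4H-pyran-4-one | O=c1c(I)coc(-c2cc(OCc3ccccc3)c(OC)c(OCc3ccccc3)c2)c1OCc1ccccc1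
F8 | step 7 | [5-(benzyloxy)-6-(3,5-bis(benzyloxy)-4-methoxyphenyl)-4-oxo-4H-pyran-3-yl]magnesium chloride | Cl[Mg]c1coc(-c2cc(OCc3ccccc3)c(OC)c(OCc3ccccc3)c2)c(OCc2ccccc2)c1=O
F9 | step 7 | chloromagnesium pentacarbonyl[5-(benzyloxy)-6-(3,5-bis(benzyloxy)-4-methoxyphenyl)-4-oxo-4H-pyran-3-carbonyl]chromate | Cl[Mg+].[O-]C(=[Cr](=C=O)(=C=O)(=C=O)(=C=O)=C=O)c1coc(-c2cc(OCc3ccccc3)c(OC)c(OCc3ccccc3)c2)c(OCc2ccccc2)c1=O
F10 | step 5 | tert-butyl 4-(benzyloxy)-5-[3,5-bis(benzyloxy)-4-methoxyphenyl]-3,5-dioxopentanoate | CC(C)(C)OC(=O)CC(=O)C(OCc1ccccc1)C(=O)c1cc(OCc2ccccc2)c(OC)c(OCc2ccccc2)c1
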